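The reading at 10 h sums up a whole curve, so I replace each curve by its mean over those hours.

the same everywhere: reagent in the second phase 0.0475 M
- delta: substrate 0.034 M; run made earlier
- beta: substrate 0.075 M; run made earlier
- flask: substrate 0.050 M; time 10 h; volume of the second phase over the first 1.0

| run | time / h | target / % |
|---|---|---|
| delta | 0.500 | 5 |
| delta | 1.50 | 9 |
| delta | 3.00 | 23 |
| delta | 4.00 | 30 |
| delta | 6.00 | 44 |
| delta | 8.00 | 53 |
| delta | 10.0 | 58 |
| beta | 1.33 | 8 |
| beta | 3.00 | 17 |
| beta | 4.00 | 23 |
| beta | 6.00 | 33 |
| beta | 8.00 | 36 |
| beta | 10.0 | 40 |

(standard deviation of a reading: 1.5 percentage points)

- in the second phase: reagent in the second phase; everything else is in the first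
- charges count per volume of the first phase; a concentration in a rate is the amount of a species over the volume of its own phase; every rate counts per litre of the first phase
- the earlier runs hold the two phases in the same ratio of volumes as the flask asked about

- how much target there is at 10 h, in percent of the substrate charged
- the change that raises the amount of target at 10 h, in percent of the substrate charged most ("none" if none brings more than 2 percentage points) (birch / ash / none)
- amount of target at 10 h, in percent of the substrate charged, after birch

- birch: doubling the transfer coefficient of the reagent in the second phase, all else as stated
- ash: doubling the amount of reagent in the second phase, all else as stated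

As mean clearing time τ I take the mean reagent not yet found as target (charge less half the final [target]) over the mean rate of target (final [target] over the time); its inverse is a mean pseudo-first-order constant. Delta gives 19.1 h at a mean [substrate] of 0.0241 M, and beta gives 10.8 h at 0.0600 M. I split τ into a constant part, 5.28 h, and a part inverse in [substrate]. The flask, at about 0.0378 M, lies between the runs, with mean clearing time τ 14.1 h.

Final [target] is then the reagent charge times the time, over τ plus half the time. At fixed mean [substrate], a relative error in the reagent charge passes on to final [target] in full, one in the time or in τ at 0.738, and one in the constant part at 0.276, while one in the substrate charge does not reach it. If the mean conversion is held instead, so that mean [substrate] moves with the substrate charge, an error in that charge passes on at 0.462. So the reagent charge must be known best. My number is 49.7%. Ash doubles the numerator, while birch, if it halves the constant part, multiplies the result by 1.16, before falling substrate is counted. That first-pass birch, 57.7%, stands above the forecast's.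

The forecast gives 50%, ash and 54%: “The reaction is the main resistance, with transfer a smaller share.”

The flask gives 47.7%; ash adds 21 percentage points, birch 4.2 points, reaching 51.8%. At that time the flask also holds 11.1% as isomer of the product, and τ, read from target readings alone, counts such a loss as a longer clearing time. From the result τ is 14.9 h, against my 14.1 h.

    reagent in the reaction phase ⇌ reagent in the second phase, rate k1*([reagent in the reaction phase] - [reagent in the second phase]/K1) per volume of the first phase (partition coefficient = 0.750, kL = 0.00312 min⁻¹)
    substrate + reagent in the reaction phase → target (k = 0.167 L mol⁻¹ min⁻¹)
    substrate → decomposition product (k = 6.00 × 10⁻⁶ min⁻¹)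
    target ⇌ isomer of the product (K = 1.96, k = 6.81 × 10⁻⁴ min⁻¹)
    reagent in the reaction phase + target → over-reaction product (k = 0.00356 L mol⁻¹ min⁻¹)

For the neighbour with 0.20 M of substrate, taking that charge as its mean [substrate], τ shrinks to 6.94 h, which gives 19.9%. That neighbour flask gives 16.4%, with 78.9% still substrate.

The runs were computed from invented constants; noise was put on by code.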